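The C6 carbinol beside C7, which carries the exocyclic C11=C13 methylene, is the retron of a [2,3]-Wittig rearrangement. The strained (E,E)-cyclodecadiene is therefore never closed head-on: O6 is reconnected to C13. The key step contracts a strain-free 13-membered bis-allylic ether (C6–O–C13, with C7=C11 locked in an O8/O12 dihydrodioxepine acetonide) to the ten-membered carbocycle. In one operation it forms C6–C7, sets C6 and C7 from the single C8 stereocentre, creates C11=C13 and releases O6 for acylation. The precursor ring is assembled without strain by macrolactonisation and transannular metathesis of a linear triene made from (R)-vinyloxirane.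

Key step: step 16

Remark: germacrane numbering is used for all intermediates (C1=C10(C14H3), C2, C3, C4(C15)=C5, C6, C7, C8, C9, C11(=C13)–C12). "Ring-E" means that the two chain or ring carbons on the olefin are trans; for C4=C5 the CIP label is Z because C15 bears oxygen. (R)-2-Vinyloxirane is taken as a commercial chiral building block.

Step 1
Reactants: 1 prop-2-yn-1-ol
Product: 2 tert-butyl(diphenyl)(prop-2-yn-1-yloxy)silane
Conditions: TBDPSCl, imidazole, CH2Cl2, 0 °C to rt
Reagents that add atoms: tert-butyldiphenylsilyl chloride, Cl[Si](c1ccccc1)(c1ccccc1)C(C)(C)C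
Why: Imidazole-promoted silylation of a primary alcohol; TBDPS is chosen because it has to outlast the acid cleavage of a TBS ether in step 10.

Step 2
Reactants: 2 tert-butyl(diphenyl)(prop-2-yn-1-yloxy)silane
Product: 3 methyl 4-[(tert-butyldiphenylsilyl)oxy]but-2-ynoate
Conditions: n-BuLi, THF, −78 °C; ClCO2Me, −78 to 0 °C
Reagents that add atoms: methyl chloroformate, COC(=O)Cl
Why: Deprotonation of the terminal alkyne and C-acylation of the lithium acetylide with a chloroformate is the standard route to ynoates and supplies C4, C5, C6 and C15.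

Step 3
Reactants: 4 (R)-2-vinyloxirane
Product: 5 (3S)-hex-1-en-5-yn-3-ol (C8 carbinol, C7 vinyl, C9, C10≡C1)
Conditions: LiC≡CH·ethylenediamine, DMSO/THF, 0 °C to rt
Reagents that add atoms: lithium acetylide–ethylenediamine complex, [Li]C#C.NCCN
Why: SN2 opening of the epoxide by a hard acetylide without Lewis acid should take place at the unsubstituted carbon, so the C–O bond at the stereocentre is untouched and C8 is carried over (the descriptor changes from R to S only through the priorities).

Step 4
Reactants: 5 (3S)-hex-1-en-5-yn-3-ol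
Product: 6 (3S)-3-[(tert-butyldimethylsilyl)oxy]hex-1-en-5-yne
Conditions: TBSCl, imidazole, DMF, rt
Reagents that add atoms: tert-butyldimethylsilyl chloride, C[Si](C)(Cl)C(C)(C)C
Why: Standard silylation of a secondary alcohol masks O8 for the organometallic steps that follow.

Step 5
Reactants: 6 (3S)-3-[(tert-butyldimethylsilyl)oxy]hex-1-en-5-yne
Product: 8 (3E,6S)-6-[(tert-butyldimethylsilyl)oxy]-4-methylocta-3,7-dien-1-ol, via alkenyl(dimethyl)alane 7 (not isolated)
Conditions: Me3Al, Cp2ZrCl2 (cat.), CH2Cl2, 0 °C to rt; volatiles removed; n-BuLi, hexane/THF, −30 °C; oxirane, −30 °C to rt; aq work-up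
Reagents that add atoms: trimethylaluminium, C[Al](C)C; oxirane, C1CO1
Why: Negishi zirconium-catalysed carboalumination adds Me and Al syn across the terminal alkyne (Me on C10, Al on C1), and the derived alanate opens oxirane with retention, so C9 and C2 end up trans (ring-E C1=C10) while the monosubstituted alkene stays inert.

Step 6
Reactants: 8 (3E,6S)-6-[(tert-butyldimethylsilyl)oxy]-4-methylocta-3,7-dien-1-ol
Product: 9 (3S,5E)-8-bromo-3-[(tert-butyldimethylsilyl)oxy]-5-methylocta-1,5-diene
Conditions: CBr4, PPh3, CH2Cl2, 0 °C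
Reagents that add atoms: carbon tetrabromide, BrC(Br)(Br)Br
Why: The Appel reaction converts the primary homoallylic alcohol into the bromide under neutral conditions that leave the silyl ether and both olefins alone.

Step 7
Reactants: 9 (3S,5E)-8-bromo-3-[(tert-butyldimethylsilyl)oxy]-5-methylocta-1,5-diene; 3 methyl 4-[(tert-butyldiphenylsilyl)oxy]but-2-ynoate
Product: 11 methyl (2Z,6E,9S)-9-[(tert-butyldimethylsilyl)oxy]-3-{[(tert-butyldiphenylsilyl)oxy]methyl}-7-methylundeca-2,6,10-trienoate, via homoallylic Grignard reagent 10 (not isolated)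
Conditions: Mg, THF, rt; CuBr·SMe2, THF, −40 °C; 3, −78 °C; sat. aq NH4Cl at −78 °C
Reagents that add atoms: none
Why: Syn-carbocupration of the ynoate at −78 °C puts C3 and copper on the same side, so protonation with retention leaves C3 trans to the ester carbon C6 and C15 cis to it (ring-E C4=C5), with C15 and C6 already differentiated by oxidation level.

Step 8
Reactants: 11 the trienoate of step 7
Product: 12 (2Z,6E,9S)-9-[(tert-butyldimethylsilyl)oxy]-3-{[(tert-butyldiphenylsilyl)oxy]methyl}-7-methylundeca-2,6,10-trien-1-ol (free O6–H)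
Conditions: DIBAL-H, CH2Cl2, −78 °C; Rochelle salt
Reagents that add atoms: none
Why: DIBAL-H reduces α,β-unsaturated esters cleanly in the 1,2-sense to allylic alcohols without touching the olefin geometry or the silyl ethers.

Step 9
Reactants: 12 the allylic alcohol of step 8; 13 methyl 2-(bromomethyl)acrylate
Product: 14 methyl 2-({[(2Z,6E,9S)-9-[(tert-butyldimethylsilyl)oxy]-3-{[(tert-butyldiphenylsilyl)oxy]methyl}-7-methylundeca-2,6,10-trien-1-yl]oxy}methyl)acrylate (C6–O–C13 ether in place)
Conditions: NaH added last to 12 and 13, THF, 0 °C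
Reagents that add atoms: none
Why: In this Williamson etherification with a very reactive allylic bromide, SN2 and SN2′ attack give the same product, and immediate trapping of the alkoxide leaves no time for silyl migration from O15 to O6.

Step 10
Reactants: 14 the ether ester of step 9
Product: 16 seco acid, 2-({[(2Z,6E,9S)-3-{[(tert-butyldiphenylsilyl)oxy]methyl}-9-hydroxy-7-methylundeca-2,6,10-trien-1-yl]oxy}methyl)acrylic acid, via silyl ether acid 15 (not isolated)
Conditions: LiOH, THF/H2O, rt; then 3 M HCl to pH 1, rt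
Reagents that add atoms: lithium hydroxide, [Li+].[OH-]
Why: Saponification of the methyl ester is followed in the same flask by aqueous acid cleavage of the secondary TBS ether, conditions under which a TBDPS ether is known to persist.

Step 11
Reactants: 16 seco acid
Product: 17 (8S) 14-membered macrolactone: ring C12(=O)–O8–C8–C9–C10=C1–C2–C3–C4=C5–C6–O–C13–C11, vinyl (C7=CH2) on C8, exocyclic methylene on C11, CH2OTBDPS on C4, both ring olefins ring-E
Conditions: 2-methyl-6-nitrobenzoic anhydride (MNBA), DMAP, CH2Cl2, slow addition (about 1 mM), rt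
Reagents that add atoms: none
Why: Shiina macrolactonisation activates the acid and not the alcohol, so the strain-free 14-membered ring closes with retention at C8.

Step 12
Reactants: 17 macrolactone
Product: 18 (8S) bicyclic butenolide: 13-membered ether ring C6–O–C13–C11=C7–C8–C9–C10=C1–C2–C3–C4=C5 bridged by O8–C12(=O) between C8 and C11
Conditions: Grubbs second-generation catalyst, 1,4-benzoquinone, toluene, 80 °C, argon sparge
Reagents that add atoms: none
Why: Ring-closing metathesis of the allyl 2-substituted acrylate motif closes a five-membered butenolide, which forces C8 and C12 cis on C7=C11 and therefore C13 trans to C8 (the geometry that step 16 needs); the trisubstituted olefins are spectators and the neutral medium spares the acidic C8–H.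

Step 13
Reactants: 18 bicyclic butenolide
Product: 19 (8S) macrocyclic ene-diol: 13-membered ether with C8–OH and C12H2OH cis on C7=C11
Conditions: DIBAL-H (excess), CH2Cl2, −78 to 0 °C; Rochelle salt
Reagents that add atoms: none
Why: Excess DIBAL-H takes butenolides by two 1,2-reductions through the lactol to the (Z)-2-ene-1,4-diol, and the non-acidic work-up avoids dehydration of the lactol to a furan.

Step 14
Reactants: 19 macrocyclic ene-diol
Product: 20 (8S) 8,12-O-isopropylidene derivative (2,2-dimethyl-4,7-dihydro-1,3-dioxepine fused on C8–C7=C11–C12), C15–OTBDPS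
Conditions: 2,2-dimethoxypropane, PPTS (cat.), CH2Cl2, rt
Reagents that add atoms: 2,2-dimethoxypropane, COC(C)(C)OC
Why: Transketalisation of cis-2-ene-1,4-diols to dihydrodioxepines is well known and gives a base-stable group that cannot migrate to an alkoxide and fixes the C8–O8 bond out of the olefin plane.

Step 15
Reactants: 20 acetonide silyl ether
Product: 21 (8S) 13-membered bis-allylic ether with 8,12-acetonide and free C15–OH
Conditions: TBAF, THF, 0 °C to rt
Reagents that add atoms: none
Why: Fluoride cleaves the only silyl ether present, which is necessary because in step 16 O15 has to be an oxide (non-leaving and directing) and not a silyloxy leaving group.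

Step 16
Reactants: 21 the 13-membered bis-allylic ether
Product: 23 (6R,7S,8S)-8,12-O-isopropylidenegermacra-1(10),4,11(13)-triene-6,8,12,15-tetraol (both ring olefins ring-E; O6, H7 and O8 on one face, C11 on the other), via dilithiated ether 22 (not isolated)
Conditions: n-BuLi (3 equiv), THF, −78 to −20 °C; H2O
Reagents that add atoms: none
Why: The first equivalent of n-BuLi forms the C15 alkoxide and a second one removes a C6 proton (allylic, α to the ring oxygen and cis to CH2OLi, so that lithium sits in a six-membered chelate), and the α-oxyallyllithium 22 undergoes a concerted suprafacial [2,3]-Wittig rearrangement through a five-membered envelope in which C6–C7 forms while O–C13 breaks and the π bond moves to C11=C13. The closest known reaction type is the [2,3]-Wittig ring contraction of 13-membered bis-allylic or allyl propargyl cyclic ethers to cyclodeca-1,5-dienols and cyclodecenynols. The ten-membered carbocycle is closed transannularly (13 to 10 ring contraction through a five-centre transition state), so no dilution or entropic price is due, the ring strain is paid by the change from carbanion to alkoxide, and C1=C10 and C4=C5 enter with their ring-E geometry already fixed. C7 is set by C8: the dihydrodioxepine holds the C8–O8 bond nearly perpendicular to the C7=C11 plane with C9 pseudo-equatorial and H8 inside (A1,3 strain), so C6 bonds to the face anti to O8 (Felkin–Anh-type overlap with σ*C–O) and C11 ends up trans to O8; C6 is set by the olefin geometry, because C13 trans to C8 together with the exo position of the C5 vinyl group on the envelope gives the anti C6/C7 relation, that is 6R,7S,8S in 23. The step needs lithiation at C6 and not at C13, C12 or C8, and [2,3] shift in preference to [1,2] shift and 1,4-elimination; the alkoxide direction, the unsubstituted C5 next to C6, the fact that an anion at C13 could only attack the fully substituted C4, the low temperature and the oxide character of O15 (it cannot leave, as a silyloxy group could) secure this. Lithium as the counter-ion and a temperature below −20 °C keep the product, a 1,5-dien-3-olate, from an anionic oxy-Cope rearrangement.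

Step 17
Reactants: 23 the germacratriene diol acetonide
Product: 24 (6R,7S,8S)-15-O-TBDPS ether of 23 (C6–OH free)
Conditions: TBDPSCl (1.05 equiv), imidazole, CH2Cl2, −20 to 0 °C
Reagents that add atoms: tert-butyldiphenylsilyl chloride, Cl[Si](c1ccccc1)(c1ccccc1)C(C)(C)C
Why: The bulky silyl chloride should discriminate between the primary C15–OH and the hindered secondary C6–OH, which is left free for acylation.

Step 18
Reactants: 25 [(tert-butyldimethylsilyl)oxy]acetaldehyde; 26 ethyl 2-(triphenyl-λ5-phosphanylidene)propanoate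
Product: 27 ethyl (2E)-4-[(tert-butyldimethylsilyl)oxy]-2-methylbut-2-enoate
Conditions: CH2Cl2, rt
Reagents that add atoms: none
Why: Wittig olefination with a stabilised, α-branched ylide is E-selective and sets the tiglate geometry of the side chain.

Step 19
Reactants: 27 the ethyl ester of step 18
Product: 28 (2E)-4-[(tert-butyldimethylsilyl)oxy]-2-methylbut-2-enoic acid
Conditions: LiOH, THF/MeOH/H2O, rt; cold dilute HCl to pH 4
Reagents that add atoms: lithium hydroxide, [Li+].[OH-]
Why: Saponification followed by a short, cold and mild acidification leaves the TBS ether and the E olefin intact.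

Step 20
Reactants: 24 the C6 alcohol; 28 the side-chain acid
Product: 29 (6R,7R,8S) 6-O-[(2E)-4-(TBSO)-2-methylbut-2-enoyl] derivative of 24 (the C7 descriptor changes only through the priorities)
Conditions: MNBA, DMAP, Et3N, CH2Cl2, rt
Reagents that add atoms: none
Why: Shiina esterification acylates hindered secondary alcohols at room temperature, which avoids Cope rearrangement of the cyclodeca-1,5-diene; acylating O6 before O8 is freed rules out a 6,12-lactone later.

Step 21
Reactants: 29 the C6 ester acetonide
Product: 30 (6R,7R,8S) 8,12-diol (C8–OH and C12H2OH free, C15–OTBDPS, side-chain OTBS)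
Conditions: PPTS (cat.), MeOH/CH2Cl2, 0 °C
Reagents that add atoms: none
Why: Acid-catalysed transketalisation cleaves the strained seven-membered acetonide much faster than primary silyl ethers, and the acid is too weak for transannular cyclisation of the diene.

Step 22
Reactants: 30 the 8,12-diol
Product: 32 (6R,7R,8S) bis-silylated target: 8,12-olide with C15–OTBDPS and side-chain OTBS, via lactol 31 (not isolated)
Conditions: TEMPO (cat.), PhI(OAc)2, CH2Cl2, rt
Reagents that add atoms: none
Why: In this TEMPO-mediated oxidative lactonisation of a 2-methylene-1,4-diol the primary allylic C12–OH is oxidised first, O8 closes the lactol, and a second oxidation gives the trans-fused α-methylene-γ-butyrolactone without touching any stereocentre.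

Step 23
Reactants: 32 the bis-silylated target
Product: 33 target CNP0344932.1, (6R,7R,8S)-15-hydroxy-6-{[(2E)-4-hydroxy-2-methylbut-2-enoyl]oxy}germacra-1(10),4,11(13)-trien-12,8-olide
Conditions: HF·pyridine, pyridine, THF, 0 °C to rt
Reagents that add atoms: none
Why: Buffered HF·pyridine removes both silyl ethers without free alkoxide or strong acid, so conjugate addition to the α-methylene lactone, acyl migration and transannular cyclisation are avoided.

Compound list
1 | prop-2-yn-1-ol | C#CCO | starting material
2 | tert-butyl(diphenyl)(prop-2-yn-1-yloxy)silane | C#CCO[Si](c1ccccc1)(c1ccccc1)C(C)(C)C | intermediate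
3 | methyl 4-[(tert-butyldiphenylsilyl)oxy]but-2-ynoate | COC(=O)C#CCO[Si](c1ccccc1)(c1ccccc1)C(C)(C)C | intermediate
4 | (R)-2-vinyloxirane | C=C[C@@H]1CO1 | starting material
5 | (3S)-hex-1-en-5-yn-3-ol | C=C[C@@H](O)CC#C | intermediate
6 | (3S)-3-[(tert-butyldimethylsilyl)oxy]hex-1-en-5-yne | C=C[C@@H](O[Si](C)(C)C(C)(C)C)CC#C | intermediate
7 | [(1E,4S)-4-(TBSO)-2-methylhexa-1,5-dien-1-yl]dimethylalane | C=C[C@@H](O[Si](C)(C)C(C)(C)C)C/C(C)=C/[Al](C)C | intermediate
8 | (3E,6S)-6-(TBSO)-4-methylocta-3,7-dien-1-ol | C=C[C@@H](O[Si](C)(C)C(C)(C)C)C/C(C)=C/CCO | intermediate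
9 | (3S,5E)-8-bromo-3-(TBSO)-5-methylocta-1,5-diene | C=C[C@@H](O[Si](C)(C)C(C)(C)C)C/C(C)=C/CCBr | intermediate
10 | Grignard reagent from 9 | C=C[C@@H](O[Si](C)(C)C(C)(C)C)C/C(C)=C/CC[Mg]Br | intermediate
11 | methyl (2Z,6E,9S)-9-(TBSO)-3-[(TBDPSO)methyl]-7-methylundeca-2,6,10-trienoate | C=C[C@@H](O[Si](C)(C)C(C)(C)C)C/C(C)=C/CC/C(CO[Si](c1ccccc1)(c1ccccc1)C(C)(C)C)=C/C(=O)OC | intermediate
12 | (2Z,6E,9S)-9-(TBSO)-3-[(TBDPSO)methyl]-7-methylundeca-2,6,10-trien-1-ol | C=C[C@@H](O[Si](C)(C)C(C)(C)C)C/C(C)=C/CC/C(CO[Si](c1ccccc1)(c1ccccc1)C(C)(C)C)=C/CO | intermediate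
13 | methyl 2-(bromomethyl)acrylate | C=C(CBr)C(=O)OC | starting material
14 | methyl 2-(alkoxymethyl)acrylate from 12 (C6–O–C13 ether) | C=C[C@@H](O[Si](C)(C)C(C)(C)C)C/C(C)=C/CC/C(CO[Si](c1ccccc1)(c1ccccc1)C(C)(C)C)=C/COCC(=C)C(=O)OC | intermediate
15 | carboxylic acid of 14, C8–OTBS still in place | C=C[C@@H](O[Si](C)(C)C(C)(C)C)C/C(C)=C/CC/C(CO[Si](c1ccccc1)(c1ccccc1)C(C)(C)C)=C/COCC(=C)C(=O)O | intermediate
16 | seco acid (C8–OH, C12O2H) | C=C[C@@H](O)C/C(C)=C/CC/C(CO[Si](c1ccccc1)(c1ccccc1)C(C)(C)C)=C/COCC(=C)C(=O)O | intermediate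
17 | (8S) 14-membered macrolactone | C=C[C@@H]1C/C(C)=C/CC/C(CO[Si](c2ccccc2)(c2ccccc2)C(C)(C)C)=C/COCC(=C)C(=O)O1 | intermediate
18 | (8S) bicyclic butenolide with 13-membered ether ring | O=C1O[C@@H]2C=C1COC/C=C(CO[Si](c3ccccc3)(c3ccccc3)C(C)(C)C)/CC/C=C(C)/C2 | intermediate
19 | (8S) macrocyclic ene-diol | O[C@@H]1/C=C(CO)/COC/C=C(CO[Si](c2ccccc2)(c2ccccc2)C(C)(C)C)/CC/C=C(C)/C1 | intermediate
20 | (8S) 8,12-acetonide, C15–OTBDPS | CC1(C)OC/C2=C\[C@@H](O1)C/C(C)=C/CC/C(CO[Si](c3ccccc3)(c3ccccc3)C(C)(C)C)=C/COC2 | intermediate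
21 | (8S) 8,12-acetonide, C15–OH (substrate of the key step) | CC1(C)OC/C2=C\[C@@H](O1)C/C(C)=C/CC/C(CO)=C/COC2 | intermediate
22 | C6-lithio C15-lithium alkoxide of 21 | CC1(C)OC/C2=C\[C@@H](O1)C/C(C)=C/CC/C(CO[Li])=C/C([Li])OC2 | intermediate
23 | (6R,7S,8S)-8,12-O-isopropylidenegermacra-1(10),4,11(13)-triene-6,8,12,15-tetraol | C=C1COC(C)(C)O[C@H]2C/C(C)=C/CC/C(CO)=C/[C@@H](O)[C@H]12 | intermediate
24 | 15-O-TBDPS ether of 23 | C=C1COC(C)(C)O[C@H]2C/C(C)=C/CC/C(CO[Si](c3ccccc3)(c3ccccc3)C(C)(C)C)=C/[C@@H](O)[C@H]12 | intermediate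
25 | [(tert-butyldimethylsilyl)oxy]acetaldehyde | O=CCO[Si](C)(C)C(C)(C)C | starting material
26 | ethyl 2-(triphenyl-λ5-phosphanylidene)propanoate | CCOC(=O)C(C)=P(c1ccccc1)(c1ccccc1)c1ccccc1 | starting material
27 | ethyl (2E)-4-(TBSO)-2-methylbut-2-enoate | CCOC(=O)/C(C)=C/CO[Si](C)(C)C(C)(C)C | intermediate
28 | (2E)-4-(TBSO)-2-methylbut-2-enoic acid | OC(=O)/C(C)=C/CO[Si](C)(C)C(C)(C)C | intermediate
29 | C6 ester of 24 with 28 | C=C1COC(C)(C)O[C@H]2C/C(C)=C/CC/C(CO[Si](c3ccccc3)(c3ccccc3)C(C)(C)C)=C/[C@@H](OC(=O)/C(C)=C/CO[Si](C)(C)C(C)(C)C)[C@H]12 | intermediate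
30 | 8,12-diol from 29 | C=C(CO)[C@@H]1[C@@H](O)C/C(C)=C/CC/C(CO[Si](c2ccccc2)(c2ccccc2)C(C)(C)C)=C/[C@H]1OC(=O)/C(C)=C/CO[Si](C)(C)C(C)(C)C | intermediate
31 | 8,12-lactol | C=C1C(O)O[C@H]2C/C(C)=C/CC/C(CO[Si](c3ccccc3)(c3ccccc3)C(C)(C)C)=C/[C@@H](OC(=O)/C(C)=C/CO[Si](C)(C)C(C)(C)C)[C@H]12 | intermediate
32 | bis-silylated target (8,12-olide) | C=C1C(=O)O[C@H]2C/C(C)=C/CC/C(CO[Si](c3ccccc3)(c3ccccc3)C(C)(C)C)=C/[C@@H](OC(=O)/C(C)=C/CO[Si](C)(C)C(C)(C)C)[C@H]12 | intermediate
33 | CNP0344932.1 | C=C1C(=O)O[C@H]2C/C(C)=C/CC/C(CO)=C/[C@@H](OC(=O)/C(C)=C/CO)[C@H]12 | target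

Total step count: 23. Longest linear sequence: 19 steps (steps 3 to 17 and 20 to 23, from 4).

Steps most likely to fail

1. Step 16 (key step).
- What may go wrong: lithiation at C13, C12 or C8 in place of C6, followed by 1,4-elimination and opening of the dioxepine; a competing [1,2]-shift; poor facial selectivity at C7.
- Fallback: direct closure of C6–C7 by carbonyl allylation, without ring contraction. It sets out from 12 and comes back at 32.
- Allylic oxidation of 12 (MnO2, CH2Cl2) should give the C6 enal F1. HF·pyridine should then give the C8 hydroxy enal F2. Acylation with 2-(bromomethyl)acrylic acid (DCC, catalytic DMAP) should give the bromomethylacrylate F3, and open-chain ring-closing metathesis the 3-(bromomethyl)butenolide enal F4.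
- An intramolecular Barbier allylation (Zn, aq NH4Cl/THF, high dilution) should join C7 to the C6 aldehyde anti to C9 and give the 6-hydroxy-8,12-olide F5. This is acylated with 28 as in step 20 to give 32.

2. Step 12.
- What may go wrong: the macrolactone may not reach the s-cis ester conformation that the metallacycle needs, so that oligomerisation by cross metathesis or ruthenium hydride migration of the allyl ether olefins takes over.
- Fallback: metathesis before macrocyclisation, with the large ring closed at the ether bond. It sets out from 12 and comes back at 18.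
- 12 is taken to the open-chain butenolide enal F4 as described under the first fallback. Luche reduction (NaBH4, CeCl3, MeOH, −78 °C) of the aldehyde should give the hydroxy bromide F6.
- A silver-promoted etherification (AgOTf, 2,6-di-tert-butylpyridine, CH2Cl2, high dilution) of O6 on C13 closes the 13-membered ring to 18.

3. Step 5.
- What may go wrong: incomplete opening of oxirane by the alanate, protodealumination on handling, or slow side reaction of the vinyl group with the excess of alane.
- Fallback: the chain is joined at C1–C2 by cross-coupling in place of C3–C4 by carbocupration, which replaces steps 5 to 7. It sets out from 6 and 3 and comes back at 11.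
- Carboalumination of 6 and quenching with iodine should give the (E)-vinyl iodide F7. Syn-addition of vinylmagnesium bromide/CuBr·SMe2 to 3 at −78 °C should give the dienoate F8. 9-BBN should hydroborate only its terminal vinyl group to give the B-alkyl borane F9.
- A B-alkyl Suzuki coupling of F9 with F7 (PdCl2(dppf), Cs2CO3, DMF/THF/H2O, rt) gives 11.

Further compounds
F1 | step 16 | (2Z,6E,9S)-9-(TBSO)-3-[(TBDPSO)methyl]-7-methylundeca-2,6,10-trienal | C=C[C@@H](O[Si](C)(C)C(C)(C)C)C/C(C)=C/CC/C(CO[Si](c1ccccc1)(c1ccccc1)C(C)(C)C)=C/C=O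
F2 | step 16 | (2Z,6E,9S)-9-hydroxy-3-[(TBDPSO)methyl]-7-methylundeca-2,6,10-trienal | C=C[C@@H](O)C/C(C)=C/CC/C(CO[Si](c1ccccc1)(c1ccccc1)C(C)(C)C)=C/C=O
F3 | step 16 | 2-(bromomethyl)acrylate of F2 at O8 | C=C[C@@H](OC(=O)C(=C)CBr)C/C(C)=C/CC/C(CO[Si](c1ccccc1)(c1ccccc1)C(C)(C)C)=C/C=O
F4 | step 16 | (8S) 3-(bromomethyl)butenolide with the C6 enal chain | O=C1O[C@H](C=C1CBr)C/C(C)=C/CC/C(CO[Si](c2ccccc2)(c2ccccc2)C(C)(C)C)=C/C=O
F5 | step 16 | (6R,7S,8S)-15-(TBDPSO)-6-hydroxygermacra-1(10),4,11(13)-trien-12,8-olide | C=C1C(=O)O[C@H]2C/C(C)=C/CC/C(CO[Si](c3ccccc3)(c3ccccc3)C(C)(C)C)=C/[C@@H](O)[C@H]12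
F6 | step 12 | (8S) 3-(bromomethyl)butenolide with free C6–OH | O=C1O[C@H](C=C1CBr)C/C(C)=C/CC/C(CO[Si](c2ccccc2)(c2ccccc2)C(C)(C)C)=C/CO
F7 | step 5 | (1E,4S)-4-(TBSO)-1-iodo-2-methylhexa-1,5-diene | C=C[C@@H](O[Si](C)(C)C(C)(C)C)C/C(C)=C/I
F8 | step 5 | methyl (2Z)-3-[(TBDPSO)methyl]penta-2,4-dienoate | COC(=O)/C=C(CO[Si](c1ccccc1)(c1ccccc1)C(C)(C)C)/C=C
F9 | step 5 | methyl (2Z)-5-(9-borabicyclo[3.3.1]nonan-9-yl)-3-[(TBDPSO)methyl]pent-2-enoate | COC(=O)/C=C(CO[Si](c1ccccc1)(c1ccccc1)C(C)(C)C)/CCB1C2CCCC1CCC2
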